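**Retrosynthetic overview**
- The target comes from acid hydrolysis of a menthyl lactone acetal (lactone carbonyl = C11 acid, acetal carbon = C12 aldehyde), after C6-selective acylation of a cis-6,9-diol with octatrienoic acid.
- The diol comes from singlet-oxygen [4+2] addition and O–O reduction on a cis-fused 6,8-dienyl lactone, so both oxygens enter from the convex face.
- Ring A is closed last, by cation–olefin cyclisation of a homoprenyl side chain onto the ring B alkene; the tether enforces the cis ring fusion.
- Ring B is made first, by Diels–Alder reaction of a geranial-derived triene with a chiral 5-menthyloxybutenolide (sets C10), then dehydrogenation to the butenolide.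
- Key step: singlet-oxygen dearomatisation of furfural turns the furan into the C8–C9–C11–C12 pseudo-acid with both final oxidation levels in place; its menthyl acetal is the only source of chirality.

Labels: drimane numbering (ring A = C1–C5, C10; ring B = C5–C10; C11 = carboxyl carbon on C9; C12 = formyl carbon on C8). β = the face of the C10 methyl group; in all tricyclic compounds H5 is β and C11 is α.
Assumption: the target is drawn as the open aldehyde–acid; it is the ring–chain tautomer of the 12-hydroxy-11,12-lactone, and hydrolysis delivers this equilibrium pair.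
Assumption: geranial of at least 95 % E purity is bought; any Z isomer would give a separable diastereomer in step 4.
Note: the acetal carbon C12 is drawn throughout as set in step 2; it is removed in step 10, so epimerisation there would not matter.

**Step 1**
Reactants: 1 furfural
Product: 3 5-hydroxyfuran-2(5H)-one (racemic), via furfural endoperoxide 2 (not isolated)
Conditions: O2, rose bengal (cat.), hν (visible), MeOH, 20 °C
Reagents that add atoms: dioxygen (O=O)
Why: Dye-sensitised photooxygenation in which singlet oxygen adds [4+2] across C2/C5 of the furan and destroys its aromaticity, and methanolysis of the endoperoxide expels the formyl carbon as methyl formate, leaving the pseudo-acid whose lactone carbonyl and lactol carbon are C11 and C12 of the target at their final oxidation levels (no defined stereocentre yet).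

**Step 2**
Reactants: 3 5-hydroxyfuran-2(5H)-one; 4 (−)-menthol
Product: 5 (5R)-5-[(1R,2S,5R)-menthyloxy]furan-2(5H)-one
Conditions: camphorsulfonic acid (cat.), toluene, reflux (Dean–Stark); crystallise from hexane at −20 °C, mother liquor re-equilibrated with acid
Reagents that add atoms: none
Why: Acid-catalysed acetal formation in which the two C5 epimers interconvert while the (5R)-acetal crystallises (crystallisation-induced diastereomer transformation), so the menthyloxy group is both the protecting group of the future aldehyde and the single source of absolute configuration.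

**Step 3**
Reactants: 6 geranial
Product: 7 (3E)-4,8-dimethylnona-1,3,7-triene
Conditions: Ph3PCH3Br, KOtBu, THF, 0 °C to 20 °C
Reagents that add atoms: methyltriphenylphosphonium bromide as its ylide methylenetriphenylphosphorane (C=P(c1ccccc1)(c1ccccc1)c1ccccc1)
Why: Wittig methylenation of the enal carbonyl leaves the E trisubstituted double bond untouched and so fixes the methyl group as the cis (inside) substituent of the diene terminus.

**Step 4**
Reactants: 5 (5R)-5-menthyloxyfuran-2(5H)-one; 7 (3E)-4,8-dimethylnona-1,3,7-triene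
Product: 8 (3R,3aR,7S,7aR)-3-menthyloxy-7-methyl-7-(4-methylpent-3-enyl)-3a,4,7,7a-tetrahydroisobenzofuran-1(3H)-one
Conditions: toluene, 2,6-di-tert-butyl-4-methylphenol (cat.), 135 °C, sealed tube, 5 d
Reagents that add atoms: none
Why: Thermal Diels–Alder reaction in which the unsubstituted diene terminus bonds to the β-carbon of the butenolide (so C9 bonds to the disubstituted terminus and the quaternary C10 is formed), the diene adds anti to the menthyloxy group and the lactone lies endo, so the inside methyl on C10 ends up cis to H9 and the (7S) centre follows from the (5R)-acetal.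

**Step 5**
Reactants: 8 Diels–Alder adduct
Product: 11 (3R,7S)-3-menthyloxy-7-methyl-7-(4-methylpent-3-enyl)-4,7-dihydroisobenzofuran-1(3H)-one, via selenide 9 (not isolated), via selenoxide 10 (not isolated)
Conditions: LiN(iPr)2, THF, −78 °C; PhSeCl (1.0 equiv); then NaIO4, NaHCO3, THF–MeOH–H2O, 20 °C
Reagents that add atoms: none
Why: Selenenylation of the lactone enolate on the convex face followed by selenoxide syn-elimination, which can only use the cis hydrogen on C8 because C10 carries none, so the C8=C9 butenolide forms regiospecifically and the C10 and C12 centres are untouched.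

**Step 6**
Reactants: 11 butenolide
Product: 13 (12R)-12-menthyloxy-5βH-drima-6,8-dien-11,12-olide, via trifluoroacetate 12 (not isolated)
Conditions: CF3CO2H–CH2Cl2 (1:3), 0 °C; evaporate; DBU, CH2Cl2, 20 °C
Reagents that add atoms: none
Why: Cation–olefin cyclisation in which protonation of the trisubstituted side-chain alkene gives the tertiary C4 cation, which bonds to C5 of the ring alkene on the face that carries the tether (axial attack, so ring A can only be cis-fused and H5 ends up cis to the C10 methyl) with trifluoroacetate capture at C6, and DBU then expels this leaving group through the vinylogous lactone enolate (E1cB) to give the conjugated diene.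

**Step 7**
Reactants: 13 cis-fused dienyl lactone
Product: 15 (12R)-6β,9β-dihydroxy-12-menthyloxy-5βH-drim-7-en-11,12-olide, via endoperoxide 14 (not isolated)
Conditions: O2, tetraphenylporphyrin (cat.), hν, CH2Cl2, 0 °C; then Zn, AcOH, 20 °C
Reagents that add atoms: dioxygen (O=O)
Why: Singlet-oxygen [4+2] cycloaddition to the s-cis diene from the convex face (the other face is covered by ring A and its C4 methyl groups) puts both new C–O bonds at C6 and C9 cis to the C10 methyl and H5, and zinc reduces the O–O bond with retention at both carbons.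

**Step 8**
Reactants: 16 (2E,4E)-hexa-2,4-dienal; 17 malonic acid
Product: 18 (2E,4E,6E)-octa-2,4,6-trienoic acid
Conditions: pyridine, piperidine (cat.), 90 °C
Reagents that add atoms: none
Why: Doebner–Knoevenagel condensation with decarboxylation gives the thermodynamically favoured E double bond.

**Step 9**
Reactants: 18 (2E,4E,6E)-octa-2,4,6-trienoic acid; 15 6β,9β-diol
Product: 20 (12R)-9β-hydroxy-12-menthyloxy-6β-[(2E,4E,6E)-octa-2,4,6-trienoyloxy]-5βH-drim-7-en-11,12-olide, via mixed anhydride 19 (not isolated)
Conditions: 2,4,6-trichlorobenzoyl chloride, Et3N, THF, 20 °C; then 15, DMAP, toluene, 20 °C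
Reagents that add atoms: none
Why: Yamaguchi esterification through the mixed anhydride is selective for the secondary allylic C6 hydroxyl because the tertiary C9 hydroxyl next to the lactone carbonyl and the quaternary C10 is too hindered, and it proceeds with retention at C6.

**Step 10**
Reactants: 20 lactone acetal ester
Product: 22 (1R,4R,4aR,8aS)-2-formyl-1-hydroxy-5,5,8a-trimethyl-4-[(2E,4E,6E)-octa-2,4,6-trienoyloxy]-1,4,4a,5,6,7,8,8a-octahydronaphthalene-1-carboxylic acid, via lactol tautomer 21 (not isolated)
Conditions: CF3CO2H–H2O–THF (1:1:4), 20 °C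
Reagents that add atoms: water (O)
Why: Acid hydrolysis of the allylic lactone acetal (oxocarbenium ion stabilised by the C7=C8 double bond) releases menthol, and the lactol opens by ring–chain tautomerism to the conjugated enal and the free C11 acid without touching any stereocentre.

**Compound list**
1 | furfural (furan-2-carbaldehyde) | O=Cc1ccco1 | starting material
2 | furfural 2,5-endoperoxide, racemic, not isolated | O=CC12C=CC(OO1)O2 | intermediate
3 | 5-hydroxyfuran-2(5H)-one, racemic lactol | OC1OC(=O)C=C1 | intermediate
4 | (−)-menthol, (1R,2S,5R)-2-isopropyl-5-methylcyclohexan-1-ol | CC(C)[C@@H]1CC[C@@H](C)C[C@H]1O | starting material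
5 | (5R)-5-[(1R,2S,5R)-menthyloxy]furan-2(5H)-one | O=C1C=C[C@H](O[C@@H]2C[C@H](C)CC[C@H]2C(C)C)O1 | intermediate
6 | geranial, (2E)-3,7-dimethylocta-2,6-dienal | CC(C)=CCC/C(C)=C/C=O | starting material
7 | (3E)-4,8-dimethylnona-1,3,7-triene | CC(C)=CCC/C(C)=C/C=C | intermediate
8 | (3R,3aR,7S,7aR)-3-[(1R,2S,5R)-menthyloxy]-7-methyl-7-(4-methylpent-3-enyl)-3a,4,7,7a-tetrahydroisobenzofuran-1(3H)-one (cis lactone; H-3a, H-7a, 7-methyl and menthyloxy on one face) | O=C1O[C@@H](O[C@@H]3C[C@H](C)CC[C@H]3C(C)C)[C@@H]2CC=C[C@](C)(CCC=C(C)C)[C@H]12 | intermediate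
9 | 7a-phenylselanyl derivative of 8 (Se on the face of H-3a), not isolated | O=C1O[C@@H](O[C@@H]3C[C@H](C)CC[C@H]3C(C)C)[C@@H]2CC=C[C@](C)(CCC=C(C)C)[C@]12[Se]c4ccccc4 | intermediate
10 | selenoxide of 9, not isolated | O=C1O[C@@H](O[C@@H]3C[C@H](C)CC[C@H]3C(C)C)[C@@H]2CC=C[C@](C)(CCC=C(C)C)[C@]12[Se](=O)c4ccccc4 | intermediate
11 | (3R,7S)-3-[(1R,2S,5R)-menthyloxy]-7-methyl-7-(4-methylpent-3-enyl)-4,7-dihydroisobenzofuran-1(3H)-one | O=C1O[C@@H](O[C@@H]3C[C@H](C)CC[C@H]3C(C)C)C2=C1[C@@](C)(CCC=C(C)C)C=CC2 | intermediate
12 | (12R)-12-menthyloxy-6β-(trifluoroacetoxy)-5βH-drim-8-en-11,12-olide, not isolated | O=C1O[C@@H](O[C@@H]4C[C@H](C)CC[C@H]4C(C)C)C2=C1[C@@]3(C)CCCC(C)(C)[C@H]3[C@H](OC(=O)C(F)(F)F)C2 | intermediate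
13 | (12R)-12-menthyloxy-5βH-drima-6,8-dien-11,12-olide (cis-fused decalin) | O=C1O[C@@H](O[C@@H]4C[C@H](C)CC[C@H]4C(C)C)C2=C1[C@@]3(C)CCCC(C)(C)[C@H]3C=C2 | intermediate
14 | (12R)-6β,9β-epidioxy-12-menthyloxy-5βH-drim-7-en-11,12-olide, not isolated | O=C1O[C@@H](O[C@@H]5C[C@H](C)CC[C@H]5C(C)C)C2=C[C@H]3OO[C@@]12[C@@]4(C)CCCC(C)(C)[C@@H]34 | intermediate
15 | (12R)-6β,9β-dihydroxy-12-menthyloxy-5βH-drim-7-en-11,12-olide | O[C@@H]1C=C2[C@H](O[C@@H]4C[C@H](C)CC[C@H]4C(C)C)OC(=O)[C@@]2(O)[C@@]3(C)CCCC(C)(C)[C@@H]13 | intermediate
16 | (2E,4E)-hexa-2,4-dienal (sorbaldehyde) | C/C=C/C=C/C=O | starting material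
17 | malonic acid | OC(=O)CC(=O)O | starting material
18 | (2E,4E,6E)-octa-2,4,6-trienoic acid | C/C=C/C=C/C=C/C(=O)O | intermediate
19 | (2E,4E,6E)-octa-2,4,6-trienoic 2,4,6-trichlorobenzoic anhydride, not isolated | C/C=C/C=C/C=C/C(=O)OC(=O)c1c(Cl)cc(Cl)cc1Cl | intermediate
20 | (12R)-9β-hydroxy-12-menthyloxy-6β-[(2E,4E,6E)-octa-2,4,6-trienoyloxy]-5βH-drim-7-en-11,12-olide | C/C=C/C=C/C=C/C(=O)O[C@@H]1C=C2[C@H](O[C@@H]4C[C@H](C)CC[C@H]4C(C)C)OC(=O)[C@@]2(O)[C@@]3(C)CCCC(C)(C)[C@@H]13 | intermediate
21 | 9β,12-dihydroxy-6β-[(2E,4E,6E)-octa-2,4,6-trienoyloxy]-5βH-drim-7-en-11,12-olide (lactol tautomer of 22), not isolated | C/C=C/C=C/C=C/C(=O)O[C@@H]1C=C2C(O)OC(=O)[C@@]2(O)[C@@]3(C)CCCC(C)(C)[C@@H]13 | intermediate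
22 | (1R,4R,4aR,8aS)-2-formyl-1-hydroxy-5,5,8a-trimethyl-4-[(2E,4E,6E)-octa-2,4,6-trienoyloxy]-1,4,4a,5,6,7,8,8a-octahydronaphthalene-1-carboxylic acid | C/C=C/C=C/C=C/C(=O)O[C@@H]1C=C(C=O)[C@@](O)(C(=O)O)[C@@]2(C)CCCC(C)(C)[C@@H]12 | target

**Step count**
Total: 10 steps. Longest linear sequence: 8 steps (1, 2, 4, 5, 6, 7, 9, 10).

**Steps most likely to fail**

Step 4. The diene terminus carries a cis methyl group and the butenolide is only a moderate dienophile, so the cycloaddition may be slow or poorly selective. The fallback sets out from triene 7 and returns at butenolide 11, so step 5 is not needed. Triene 7 is heated with dimethyl but-2-ynedioate, a much stronger dienophile, to give racemic dimethyl 3-methyl-3-(4-methylpent-3-enyl)cyclohexa-1,4-diene-1,2-dicarboxylate F1. Saponification (LiOH) and ring closure with Ac2O give 4-methyl-4-(4-methylpent-3-enyl)-4,7-dihydroisobenzofuran-1,3-dione F2. LiAlH(OtBu)3 at −78 °C reduces the less hindered carbonyl (remote from the quaternary carbon) to 3-hydroxy-7-methyl-7-(4-methylpent-3-enyl)-4,7-dihydroisobenzofuran-1(3H)-one F3. Acetalisation with (−)-menthol 4 (camphorsulfonic acid) and separation of the diastereomeric acetals, a resolution, gives 11.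

Step 6. The side-chain cation must add to a disubstituted ring alkene and leaves a secondary cation, so hydride shifts or simple addition of acid to the side chain may compete. The fallback sets out from 11 and returns at 13, closing ring A by a radical path instead of a cationic one. A chloro[N,N′-bis(3,5-di-tert-butylsalicylidene)-1,2-cyclohexanediaminato]cobalt catalyst (Co(salen)Cl type, trivalent cobalt) with a few mol % PhSiH3 transfers a hydrogen atom to the trisubstituted alkene. The tertiary C4 radical closes onto C5 (6-exo, again only cis fusion possible), and the catalyst takes back a hydrogen atom from C7 to give diene 13 directly. No new compound is made (F0).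

Step 7. The diene is conjugated to the lactone carbonyl and therefore electron-poor toward singlet oxygen, and the β-menthyloxy group may erode the face selectivity. The fallback sets out from 13 and returns at 15, using the electron-poor character of the diene in a stepwise ionic 1,4-dioxygenation. The potassium salt of (E)-benzaldoxime adds as a hydroxide equivalent to C6 (oxa-1,6-addition from the convex face). The extended enolate is hydroxylated at C9 with 2-(phenylsulfonyl)-3-phenyloxaziridine to give (12R)-6β-(benzylideneaminooxy)-9β-hydroxy-12-menthyloxy-5βH-drim-7-en-11,12-olide F4. KOtBu then fragments the oxime ether to diol 15.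

**Further compounds**
F1 | step 4 | dimethyl 3-methyl-3-(4-methylpent-3-enyl)cyclohexa-1,4-diene-1,2-dicarboxylate (racemic) | COC(=O)C1=C(C(=O)OC)C(C)(CCC=C(C)C)C=CC1
F2 | step 4 | 4-methyl-4-(4-methylpent-3-enyl)-4,7-dihydroisobenzofuran-1,3-dione (racemic) | O=C1OC(=O)C2=C1C(C)(CCC=C(C)C)C=CC2
F3 | step 4 | 3-hydroxy-7-methyl-7-(4-methylpent-3-enyl)-4,7-dihydroisobenzofuran-1(3H)-one (racemic lactol) | O=C1OC(O)C2=C1C(C)(CCC=C(C)C)C=CC2
F0 | step 6 | none | none
F4 | step 7 | (12R)-6β-[(E)-benzylideneaminooxy]-9β-hydroxy-12-menthyloxy-5βH-drim-7-en-11,12-olide | c5ccccc5/C=N/O[C@@H]1C=C2[C@H](O[C@@H]4C[C@H](C)CC[C@H]4C(C)C)OC(=O)[C@@]2(O)[C@@]3(C)CCCC(C)(C)[C@@H]13
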